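# Proposed total synthesis of CNP0284832.0 (compound 22)

## Analysis of the target

Target 22 is a biflavone of the 3-aryl type. A 5-hydroxy-7-methoxychromone (benzo ring A: C4a, C5, C6, C7, C8, C8a; pyranone ring C: O1, C2, C3, C4) carries the 4-hydroxyphenyl ring B on C2 and the central phenol ring E on C3 (E1 to E6, E3 bonded to C3, hydroxyl on E4). E1 is bonded to C2'' of a second, unmethylated 5'',7''-dihydroxychromone, made of pyranone ring F and benzo ring D. There is no stereocentre, and the hindered C3–E3 axis carries no descriptor, so no configuration has to be set or related. The sensitive groups are five free phenols, two of them chelated to a pyranone carbonyl (5-OH and 5''-OH), two electron-rich phloroglucinol-type rings, and two chromone C2 carbons that behave as vinylogous ester carbons towards hard nucleophiles. Three things make the synthesis hard: the C3–E3 bond is crowded by ring B, the C4 carbonyl and the E4 oxygen; rings A and D have the same oxygen pattern but only C7 of ring A is methylated; and two pyranone rings must be closed in a controlled order. The plan rests on ring A: it has oxygen on the alternate carbons C5, C7 and C8a and is fused through C4a–C8a to ring C, so the sequence C4, C4a, C8a, C8, C7, C6, C5 is a folded poly-beta-carbonyl chain whose first carbonyl (C4) and enol oxygen (O1) already sit in a 4-pyrone. Folding this chain by a C4a–C5 Claisen condensation on a preformed 2,3-diaryl-4-pyrone gives ring A as the free 5,7-diol, in which chelation tells the two hydroxyls apart for the single methylation.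

## Retrosynthetic reasoning

**22 from 21.** All five phenols are masked as benzyl ethers in 21 and released together at the end. The C7 methyl ether is the only oxygen substituent that survives hydrogenolysis, so the methyl group must be placed before ring D exists.

**Ring F: 21 from 20, 20 from 19, 19 from 16 and 18.** O1''–C2'' is cut first (cyclodehydration of diketone 20), then C2''–C3'' (acyl shift within aryl ester 19), then the ester bond between acid 16 and phenol 18. Ring D and ring F are built last, so the 5'' and 7'' oxygens arrive already benzylated from 18 and never compete with the ring A diol for the methyl group. The E1 carboxyl of 16 is at the oxidation level of C2''. Phenol 18 comes from 17 by capping its two non-chelated hydroxyls.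

**16 from 15, 14 and 13.** These are functional group changes: ester hydrolysis, benzylation of the 5-OH and methylation of the 7-OH. The 5-OH has to be capped because a chelated phenol on the acid partner would compete with the equally chelated phenol of 18 in the esterification. Methylation comes first because only in free diol 13 are the two hydroxyls differentiated by chelation.

**Key disconnection: 13 from 12.** The C4a–C5 bond of ring A is cut. Cutting ring C instead would need a preformed phloroglucinol with its oxygens already differentiated. Cutting C4a–C5 sends ring A back to a beta-keto ester chain on C8a of a 4-pyrone, so that ring A is made from acyclic carbon and appears as the free diol. The forward reaction must make pyrone carbon C4a attack the ester carbon (Claisen folding) and must suppress aldol foldings and chain cleavage.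

**12 from 10 through 11.** The C6–C7 bond is cut: the ketone C7 is the carboxyl carbon of acid 10, and C6 with the ester C5 is added by a decarboxylative two-carbon homologation of activated acid 11. This tolerates the pyrone and the ring E ester.

**10 from 9.** The C7–C8 bond is cut: C8 is the 6-methyl group of pyrone 9, which is vinylogously acidic and can take up a one-carbon electrophile.

**9 from 5 and 6 through 7 and 8.** O1–C2 and C3–C4 are cut. Ketene 7, released from 6, supplies O1, C8a, C4a, C4 and the methyl carbon C8. Enamine 5 supplies C2 and C3 with rings B and E already attached. Polarity fixes the orientation, and loss of the amine from 8 aromatises the pyrone.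

**5 from 4, 4 from 2 and 3, 2 from 1.** The C3–E3 bond is cut at the stage of deoxybenzoin 4. There it is an sp3 carbon–aryl bond formed by arylation of the methyl ketone enolate of 3 with bromide 2, before C3 is flanked by ring B and the C4 carbonyl in a ring. The most crowded bond of the target is thus made as the least crowded bond of the route. Bromide 2 is the benzyl ether of 1, whose ester is the future C2''.

## Alternatives that were turned down

**Alternative 1:** Ring E is cut at E2–E3 and E4–E5 and is grown on a finished methoxyflavone. In the forward key step the bis(silyl) ketene acetal A3, which carries the whole methoxyflavone on its nucleophilic carbon, adds across C6 and C3 of methyl coumalate A2. Decarboxylative loss of the lactone bridge and of one silyloxy group then aromatises the adduct to benzoate A1.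
- For: the crowded C3–E3 bond is never made by coupling, the polarity of the pyranone and the ketene acetal dictates the substitution pattern of ring E, and cycloadditions of this pyranone with ketene acetals are a known route to benzoates.
- Against: the nucleophilic carbon of A3 sits between the C2 aryl group and the C4 carbonyl, so the cycloaddition must take place at a hindered carbon and needs heat, under which silyl ketene acetals are labile. Rings A and C, the methyl ether and a C3 acetic acid arm must all be made first by a separate flavone synthesis. A1 then needs the same ring F endgame as 16, plus an exchange of the silyl ether.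
- Comparison: alternative 1 is equal on the endgame and stronger in guaranteeing the ring E pattern, but longer. The chosen route matches its advantage on the crowded bond by a simple enolate arylation (2 and 3 to 4) and adds a ring A construction that delivers the diol needed for regioselective methylation.

**Alternative 2:** Ring C is cut at C3–C4 and O1–C8a, with ring F already in place on ring E. In the forward key step the lithium enolate of ketone A5 is C-acylated by the 2-fluoroaroyl chloride A6. On warming with carbonate in a dipolar solvent, the enolate oxygen of the resulting diketone displaces fluoride in an addition–elimination ortho to the ketone and gives A4.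
- For: every stage is a known reaction on a known substrate class, the plan is the most convergent of the four, the C3–E3 bond already exists in A5, and A4 is one or two deprotection steps from the target. On precedent and probably on step count this alternative is stronger than the chosen strategy.
- Against: A4 carries two methyl ethers, so the C7 ether must be kept while the peri C5 ether is cleaved, and this rests entirely on chelation-controlled dealkylation at the very end. A5 needs a long linear preparation, since ring F must be built on ring E before the deoxybenzoin is assembled. C-acylation must win over O-acylation at a hindered enolate with a 2,6-disubstituted aroyl chloride.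
- Comparison: the chosen strategy offers instead a ring A that is born as the free diol, so the methyl group is placed by innate reactivity early and is proven before the second chromone is added. It also tests a short biomimetic construction. The bond logic of alternative 2 is kept in reserve as the fallback for step 7, starting from 4.

**Alternative 3:** Ring F is cut at C4a''–C4'', C4''–C3'' and O1''–C2'' and is closed last. In the forward key step a palladium-catalysed carbonylative coupling joins iodoarene triacetate A8 to the E1 ethynyl group of A9 through a new carbonyl carbon. The amine base uncovers an ortho phenoxide, which closes on the ynone and gives A7.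
- For: ring F is made in one operation under weakly basic conditions, without the strong base of an acyl shift, and the 5'' and 7'' hydroxyls appear free. For this ring alone it is shorter than steps 10, 12, 13 and 14 of the chosen route.
- Against: A8 is an electron-rich aryl iodide with two ortho substituents, so oxidative addition and carbonyl insertion are slow and direct alkyne coupling without carbonyl insertion competes. Closure of the phenoxide can go 5-exo to an aurone instead of 6-endo. Only one of three acetates should leave before cyclisation. The alternative says nothing about rings A and C or the C3–E3 bond, and A9 needs the whole methoxyflavone half plus two or three steps to turn the E1 substituent into an alkyne.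
- Comparison: alternative 3 is stronger in step economy for ring F. The chosen strategy keeps the classical sequence because its regiochemistry is unambiguous (a flavone, never an aurone) and because it uses the E1 ester that substrate 12 of the key step already carries.

Key step: step 7

Remark on the chemistry: the hindered C3–E3 axis is taken as rotationally labile, since the target structure carries no axial descriptor; 22 is treated as achiral and no step has to control configuration.

## Route

Step 1
Reactants: 1 methyl 3-bromo-4-hydroxybenzoate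
Product: 2 methyl 4-(benzyloxy)-3-bromobenzoate
Conditions: BnBr (1.1 equiv), K2CO3, DMF, rt
Reagents that add atoms: benzyl bromide, BrCc1ccccc1
Why: Williamson O-benzylation of the phenoxide. The benzyl ether withstands the base, Lewis acid and magnesium steps that follow and leaves with the other benzyl groups in step 15.

Step 2
Reactants: 2 methyl 4-(benzyloxy)-3-bromobenzoate; 3 1-[4-(benzyloxy)phenyl]ethan-1-one (4'-benzyloxyacetophenone)
Product: 4 methyl 4-(benzyloxy)-3-{2-[4-(benzyloxy)phenyl]-2-oxoethyl}benzoate
Conditions: Pd2(dba)3 (2 mol %), Xantphos (4.5 mol %), K3PO4, toluene, 90 °C; 3 in slight excess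
Reagents that add atoms: none
Why: Palladium-catalysed ketone alpha-arylation: zerovalent palladium inserts into the C–Br bond of 2, the potassium enolate of 3 replaces bromide on palladium, and reductive elimination forms the future C3–E3 bond. K3PO4 is basic enough for the aryl methyl ketone but spares the methyl ester, and the wide-bite-angle ligand together with the ortho benzyloxy group should hold the reaction at monoarylation.

Step 3
Reactants: 4 methyl 4-(benzyloxy)-3-{2-[4-(benzyloxy)phenyl]-2-oxoethyl}benzoate
Product: 5 methyl 4-(benzyloxy)-3-{2-[4-(benzyloxy)phenyl]-2-(morpholin-4-yl)ethenyl}benzoate (morpholine enamine; double-bond geometry undefined and of no consequence; used crude after filtration under argon)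
Conditions: morpholine (6 equiv), TiCl4 (0.6 equiv), toluene, 0 °C to rt
Reagents that add atoms: morpholine, C1COCCN1
Why: TiCl4-mediated enamine formation: TiCl4 activates the conjugated, hindered ketone and removes the water irreversibly, which azeotropic methods do poorly for deoxybenzoins. The amine-complexed titanium reagent should leave the ester and the benzyl ethers alone at room temperature.

Step 4
Reactants: 5 methyl 4-(benzyloxy)-3-{2-[4-(benzyloxy)phenyl]-2-(morpholin-4-yl)ethenyl}benzoate; 6 2,2,6-trimethyl-4H-1,3-dioxin-4-one
Product: 9 methyl 4-(benzyloxy)-3-{2-[4-(benzyloxy)phenyl]-6-methyl-4-oxo-4H-pyran-3-yl}benzoate, via acetylketene 7 (not isolated), via morpholino-dihydropyranone cycloadduct 8 (not isolated)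
Conditions: 6 (2 equiv, slow addition), toluene, 110 °C, argon sweep; then 1 M HCl, THF, rt
Reagents that add atoms: none
Why: Heating 6 expels acetone in a retro-[4+2] reaction, and acetylketene 7 is intercepted by the electron-rich enamine in the known enamine–acylketene route to 4-pyrones (hetero-Diels–Alder, or C-acylation followed by O-closure). Polarity fixes the regiochemistry: the nucleophilic enamine carbon bonds to the ketene carbon (C3–C4) and the acetyl oxygen to the aminal carbon (O1–C2). Loss of morpholine from 8, completed by the acid wash, gives the aromatic pyrone, and both transient stereocentres of 8 disappear.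

Step 5
Reactants: 9 methyl 4-(benzyloxy)-3-{2-[4-(benzyloxy)phenyl]-6-methyl-4-oxo-4H-pyran-3-yl}benzoate
Product: 10 {6-[4-(benzyloxy)phenyl]-5-[2-(benzyloxy)-5-(methoxycarbonyl)phenyl]-4-oxo-4H-pyran-2-yl}acetic acid
Conditions: LiN(SiMe3)2 (2.2 equiv), THF, −78 °C; CO2 (dry gas), −78 to −20 °C; cold 1 M HCl; used without heating
Reagents that add atoms: carbon dioxide, O=C=O
Why: Lateral (vinylogous) deprotonation of the 6-methyl group of a 4-pyrone gives a dienolate that is carboxylated at the exocyclic carbon (C7–C8). The hindered amide base does not add to the ring E ester at −78 °C, and the second equivalent covers the more acidic methylene of the product.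

Step 6
Reactants: 10 {6-[4-(benzyloxy)phenyl]-5-[2-(benzyloxy)-5-(methoxycarbonyl)phenyl]-4-oxo-4H-pyran-2-yl}acetic acid
Product: 12 methyl 4-(benzyloxy)-3-{2-[4-(benzyloxy)phenyl]-6-(4-methoxy-2,4-dioxobutyl)-4-oxo-4H-pyran-3-yl}benzoate, via acyl imidazolide 11 (not isolated)
Conditions: CDI (1.1 equiv), THF, 0 °C to rt; then MeO2CCH2CO2K (2 equiv), MgCl2 (2 equiv), Et3N (3 equiv), MeCN, rt to 40 °C; 1 M HCl
Reagents that add atoms: potassium methyl malonate, [K+].[O-]C(=O)CC(=O)OC
Why: Masamune–Brooks homologation: acyl imidazolide 11 C-acylates the magnesium enolate of the malonate half-ester, and the adduct loses carbon dioxide to give the beta-keto ester (C6–C7). The conditions are near neutral and should not touch the pyrone, the benzoate or the benzyl ethers.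

Step 7
Reactants: 12 methyl 4-(benzyloxy)-3-{2-[4-(benzyloxy)phenyl]-6-(4-methoxy-2,4-dioxobutyl)-4-oxo-4H-pyran-3-yl}benzoate
Product: 13 methyl 4-(benzyloxy)-3-{2-[4-(benzyloxy)phenyl]-5,7-dihydroxy-4-oxo-4H-chromen-3-yl}benzoate
Conditions: Mg(OMe)2 (6 equiv), MeOH/THF, 65 °C, argon; then cold 2 M HCl
Reagents that add atoms: none
Why: Proposed new method: Mg(OMe)2 turns the beta-keto ester terminus of 12 into its magnesium chelate and, in equilibrium, removes a proton from the C8 methylene, which is alpha to the C7 ketone and vinylogous to the pyrone carbonyl, so that the charge of the resulting dienolate appears on pyrone C5 (the future C4a). This carbon attacks the ester carbon (the future C5) that magnesium holds close and activates, methoxide leaves, and the C4a–C5 bond is formed; the two new ring carbonyls at C5 and C7 then enolise to the aromatic 5,7-diol, which as its magnesium phenoxide makes the sequence irreversible. The closest known reaction type is the Mg(OMe)2-induced Claisen cyclisation of 3,5,7-trioxo esters and of pyrone-masked polyketide chains to acylphloroglucinols; new here is that the nucleophilic carbon belongs to an intact 2,3-diaryl-4-pyrone. Ring A closes in the 6-exo-trig mode (enolate carbon onto an ester carbonyl that is exocyclic to the forming ring), and no stereocentre arises. The selectivity needed is Claisen folding over aldol folding and over cleavage of the chain. The substrate secures it in three ways: the C4 carbonyl is a vinylogous ester locked in the pyrone, so that attack of the ester methylene on it would demand a bridged bicycle; C3 is fully substituted and cannot serve as a second nucleophile; and the enolised, chelated C7 ketone is shielded from retro-Claisen attack by methoxide. Ring opening of the pyrone by methoxide is held back by the two aryl groups at C2 and by the negative charge of the substrate, and acidic work-up would close ring C again in any case. The ring E methyl ester can only exchange methoxide for methoxide in this medium, and the benzyl ethers are inert.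

Step 8
Reactants: 13 methyl 4-(benzyloxy)-3-{2-[4-(benzyloxy)phenyl]-5,7-dihydroxy-4-oxo-4H-chromen-3-yl}benzoate
Product: 14 methyl 4-(benzyloxy)-3-{2-[4-(benzyloxy)phenyl]-5-hydroxy-7-methoxy-4-oxo-4H-chromen-3-yl}benzoate
Conditions: MeI (1.1 equiv), K2CO3 (1.2 equiv), acetone, rt
Reagents that add atoms: iodomethane, CI
Why: Regioselective Williamson methylation: the 7-OH is the more acidic hydroxyl (vinylogous to the C4 carbonyl) and is free, whereas the 5-OH is tied up in a hydrogen bond to the C4 carbonyl and should not react with one equivalent of MeI under carbonate at room temperature.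

Step 9
Reactants: 14 methyl 4-(benzyloxy)-3-{2-[4-(benzyloxy)phenyl]-5-hydroxy-7-methoxy-4-oxo-4H-chromen-3-yl}benzoate
Product: 15 methyl 4-(benzyloxy)-3-{5-(benzyloxy)-2-[4-(benzyloxy)phenyl]-7-methoxy-4-oxo-4H-chromen-3-yl}benzoate
Conditions: BnBr (1.5 equiv), K2CO3 (3 equiv), nBu4NI (cat.), DMF, 70 °C
Reagents that add atoms: benzyl bromide, BrCc1ccccc1
Why: Forcing Williamson benzylation of the chelated 5-OH (dipolar solvent, heat, iodide catalysis). The cap is needed so that this phenol cannot compete with the phenol of 18 in step 12.

Step 10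
Reactants: 15 methyl 4-(benzyloxy)-3-{5-(benzyloxy)-2-[4-(benzyloxy)phenyl]-7-methoxy-4-oxo-4H-chromen-3-yl}benzoate
Product: 16 4-(benzyloxy)-3-{5-(benzyloxy)-2-[4-(benzyloxy)phenyl]-7-methoxy-4-oxo-4H-chromen-3-yl}benzoic acid
Conditions: LiOH (4 equiv), THF/MeOH/H2O, 45 °C; then 1 M HCl
Reagents that add atoms: lithium hydroxide, [Li+].[OH-]
Why: Saponification of the unhindered ring E methyl benzoate. C2 of the chromone is fully substituted and shielded by two aryl groups, so hydroxide addition there should not compete at this temperature.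

Step 11
Reactants: 17 1-(2,4,6-trihydroxyphenyl)ethan-1-one (2,4,6-trihydroxyacetophenone)
Product: 18 1-[2,4-bis(benzyloxy)-6-hydroxyphenyl]ethan-1-one
Conditions: BnBr (2.05 equiv), K2CO3, DMF, rt
Reagents that add atoms: benzyl bromide, BrCc1ccccc1
Why: Williamson benzylation of the two hydroxyls that are not chelated. The hydroxyl hydrogen-bonded to the acetyl group is the least nucleophilic and should stay free with two equivalents of BnBr at room temperature.

Step 12
Reactants: 16 4-(benzyloxy)-3-{5-(benzyloxy)-2-[4-(benzyloxy)phenyl]-7-methoxy-4-oxo-4H-chromen-3-yl}benzoic acid; 18 1-[2,4-bis(benzyloxy)-6-hydroxyphenyl]ethan-1-one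
Product: 19 2-acetyl-3,5-bis(benzyloxy)phenyl 4-(benzyloxy)-3-{5-(benzyloxy)-2-[4-(benzyloxy)phenyl]-7-methoxy-4-oxo-4H-chromen-3-yl}benzoate
Conditions: EDC·HCl (1.5 equiv), DMAP (0.5 equiv), CH2Cl2, rt
Reagents that add atoms: none
Why: Steglich esterification: DMAP transfers the acyl group of the O-acylisourea of 16 to the phenol of 18. Every other oxygen in both partners is etherified, so only one ester can form.

Step 13
Reactants: 19 2-acetyl-3,5-bis(benzyloxy)phenyl 4-(benzyloxy)-3-{5-(benzyloxy)-2-[4-(benzyloxy)phenyl]-7-methoxy-4-oxo-4H-chromen-3-yl}benzoate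
Product: 20 1-[2,4-bis(benzyloxy)-6-hydroxyphenyl]-3-(4-(benzyloxy)-3-{5-(benzyloxy)-2-[4-(benzyloxy)phenyl]-7-methoxy-4-oxo-4H-chromen-3-yl}phenyl)propane-1,3-dione
Conditions: KOtBu (3 equiv), THF, 0 °C to rt; then 1 M HCl
Reagents that add atoms: none
Why: Baker–Venkataraman rearrangement: the acetyl enolate attacks the neighbouring ester carbonyl through a six-membered transition state and the acyl group moves from oxygen to carbon (C2''–C3''), driven by formation of the stabilised diketone enolate and phenoxide. Anhydrous alkoxide avoids hydrolysis of the aryl ester, and the substrate has no other enolisable position.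

Step 14
Reactants: 20 1-[2,4-bis(benzyloxy)-6-hydroxyphenyl]-3-(4-(benzyloxy)-3-{5-(benzyloxy)-2-[4-(benzyloxy)phenyl]-7-methoxy-4-oxo-4H-chromen-3-yl}phenyl)propane-1,3-dione
Product: 21 5-(benzyloxy)-3-{2-(benzyloxy)-5-[5,7-bis(benzyloxy)-4-oxo-4H-chromen-2-yl]phenyl}-2-[4-(benzyloxy)phenyl]-7-methoxy-4H-chromen-4-one
Conditions: TsOH·H2O (0.2 equiv), toluene, 90 °C
Reagents that add atoms: none
Why: Acid-catalysed cyclodehydration of a 2-hydroxyphenyl 1,3-diketone: the phenol adds to the carbonyl bound to E1 and water is lost, closing pyranone ring F (O1''–C2''). A sulfonic acid in toluene is mild towards benzyl ethers, and partial loss of the peri 5''-O-benzyl group would be harmless because step 15 removes all of them.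

Step 15
Reactants: 21 5-(benzyloxy)-3-{2-(benzyloxy)-5-[5,7-bis(benzyloxy)-4-oxo-4H-chromen-2-yl]phenyl}-2-[4-(benzyloxy)phenyl]-7-methoxy-4H-chromen-4-one
Product: 22 3-[5-(5,7-dihydroxy-4-oxo-4H-chromen-2-yl)-2-hydroxyphenyl]-5-hydroxy-2-(4-hydroxyphenyl)-7-methoxy-4H-chromen-4-one (target)
Conditions: H2 (1 atm), 10% Pd/C, THF/MeOH, rt; stopped at full debenzylation
Reagents that add atoms: none
Why: Hydrogenolysis of the five aryl benzyl ethers over Pd/C. The aryl methyl ether is inert, and the conjugated C2=C3 and C2''=C3'' bonds of the chromones should survive at atmospheric pressure if the reaction is stopped once debenzylation is complete.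

## Compound list

1 | methyl 3-bromo-4-hydroxybenzoate | COC(=O)c1ccc(O)c(Br)c1 | starting material
2 | methyl 4-(benzyloxy)-3-bromobenzoate | COC(=O)c1ccc(OCc2ccccc2)c(Br)c1 | intermediate
3 | 1-[4-(benzyloxy)phenyl]ethan-1-one | CC(=O)c1ccc(OCc2ccccc2)cc1 | starting material
4 | methyl 4-(benzyloxy)-3-{2-[4-(benzyloxy)phenyl]-2-oxoethyl}benzoate | COC(=O)c1ccc(OCc2ccccc2)c(CC(=O)c2ccc(OCc3ccccc3)cc2)c1 | intermediate
5 | methyl 4-(benzyloxy)-3-{2-[4-(benzyloxy)phenyl]-2-(morpholin-4-yl)ethenyl}benzoate (geometry undefined) | COC(=O)c1ccc(OCc2ccccc2)c(C=C(N2CCOCC2)c2ccc(OCc3ccccc3)cc2)c1 | intermediate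
6 | 2,2,6-trimethyl-4H-1,3-dioxin-4-one | CC1=CC(=O)OC(C)(C)O1 | starting material
7 | acetylketene (but-1-ene-1,3-dione) | CC(=O)C=C=O | intermediate (not isolated)
8 | methyl 4-(benzyloxy)-3-{2-[4-(benzyloxy)phenyl]-6-methyl-2-(morpholin-4-yl)-4-oxo-3,4-dihydro-2H-pyran-3-yl}benzoate (mixture of diastereomers, racemic) | COC(=O)c1ccc(OCc2ccccc2)c(C3C(=O)C=C(C)OC3(N4CCOCC4)c5ccc(OCc6ccccc6)cc5)c1 | intermediate (not isolated)
9 | methyl 4-(benzyloxy)-3-{2-[4-(benzyloxy)phenyl]-6-methyl-4-oxo-4H-pyran-3-yl}benzoate | COC(=O)c1ccc(OCc2ccccc2)c(-c2c(-c3ccc(OCc4ccccc4)cc3)oc(C)cc2=O)c1 | intermediate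
10 | {6-[4-(benzyloxy)phenyl]-5-[2-(benzyloxy)-5-(methoxycarbonyl)phenyl]-4-oxo-4H-pyran-2-yl}acetic acid | COC(=O)c1ccc(OCc2ccccc2)c(-c2c(-c3ccc(OCc4ccccc4)cc3)oc(CC(=O)O)cc2=O)c1 | intermediate
11 | methyl 4-(benzyloxy)-3-{2-[4-(benzyloxy)phenyl]-6-[2-(1H-imidazol-1-yl)-2-oxoethyl]-4-oxo-4H-pyran-3-yl}benzoate | COC(=O)c1ccc(OCc2ccccc2)c(-c2c(-c3ccc(OCc4ccccc4)cc3)oc(CC(=O)n3ccnc3)cc2=O)c1 | intermediate (not isolated)
12 | methyl 4-(benzyloxy)-3-{2-[4-(benzyloxy)phenyl]-6-(4-methoxy-2,4-dioxobutyl)-4-oxo-4H-pyran-3-yl}benzoate | COC(=O)CC(=O)Cc1cc(=O)c(-c2cc(C(=O)OC)ccc2OCc2ccccc2)c(-c2ccc(OCc3ccccc3)cc2)o1 | intermediate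
13 | methyl 4-(benzyloxy)-3-{2-[4-(benzyloxy)phenyl]-5,7-dihydroxy-4-oxo-4H-chromen-3-yl}benzoate | COC(=O)c1ccc(OCc2ccccc2)c(-c2c(-c3ccc(OCc4ccccc4)cc3)oc3cc(O)cc(O)c3c2=O)c1 | intermediate
14 | methyl 4-(benzyloxy)-3-{2-[4-(benzyloxy)phenyl]-5-hydroxy-7-methoxy-4-oxo-4H-chromen-3-yl}benzoate | COC(=O)c1ccc(OCc2ccccc2)c(-c2c(-c3ccc(OCc4ccccc4)cc3)oc3cc(OC)cc(O)c3c2=O)c1 | intermediate
15 | methyl 4-(benzyloxy)-3-{5-(benzyloxy)-2-[4-(benzyloxy)phenyl]-7-methoxy-4-oxo-4H-chromen-3-yl}benzoate | COC(=O)c1ccc(OCc2ccccc2)c(-c2c(-c3ccc(OCc4ccccc4)cc3)oc3cc(OC)cc(OCc4ccccc4)c3c2=O)c1 | intermediate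
16 | 4-(benzyloxy)-3-{5-(benzyloxy)-2-[4-(benzyloxy)phenyl]-7-methoxy-4-oxo-4H-chromen-3-yl}benzoic acid | OC(=O)c1ccc(OCc2ccccc2)c(-c2c(-c3ccc(OCc4ccccc4)cc3)oc3cc(OC)cc(OCc4ccccc4)c3c2=O)c1 | intermediate
17 | 1-(2,4,6-trihydroxyphenyl)ethan-1-one | CC(=O)c1c(O)cc(O)cc1O | starting material
18 | 1-[2,4-bis(benzyloxy)-6-hydroxyphenyl]ethan-1-one | CC(=O)c1c(O)cc(OCc2ccccc2)cc1OCc1ccccc1 | intermediate
19 | 2-acetyl-3,5-bis(benzyloxy)phenyl 4-(benzyloxy)-3-{5-(benzyloxy)-2-[4-(benzyloxy)phenyl]-7-methoxy-4-oxo-4H-chromen-3-yl}benzoate | CC(=O)c1c(OC(=O)c2ccc(OCc3ccccc3)c(-c3c(-c4ccc(OCc5ccccc5)cc4)oc4cc(OC)cc(OCc5ccccc5)c4c3=O)c2)cc(OCc2ccccc2)cc1OCc1ccccc1 | intermediate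
20 | 1-[2,4-bis(benzyloxy)-6-hydroxyphenyl]-3-(4-(benzyloxy)-3-{5-(benzyloxy)-2-[4-(benzyloxy)phenyl]-7-methoxy-4-oxo-4H-chromen-3-yl}phenyl)propane-1,3-dione | O=C(CC(=O)c1c(O)cc(OCc2ccccc2)cc1OCc1ccccc1)c1ccc(OCc2ccccc2)c(-c2c(-c3ccc(OCc4ccccc4)cc3)oc3cc(OC)cc(OCc4ccccc4)c3c2=O)c1 | intermediate
21 | 5-(benzyloxy)-3-{2-(benzyloxy)-5-[5,7-bis(benzyloxy)-4-oxo-4H-chromen-2-yl]phenyl}-2-[4-(benzyloxy)phenyl]-7-methoxy-4H-chromen-4-one | COc1cc(OCc2ccccc2)c2c(=O)c(-c3cc(-c4cc(=O)c5c(OCc6ccccc6)cc(OCc6ccccc6)cc5o4)ccc3OCc3ccccc3)c(-c3ccc(OCc4ccccc4)cc3)oc2c1 | intermediate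
22 | 3-[5-(5,7-dihydroxy-4-oxo-4H-chromen-2-yl)-2-hydroxyphenyl]-5-hydroxy-2-(4-hydroxyphenyl)-7-methoxy-4H-chromen-4-one | COc1cc(O)c2c(=O)c(-c3cc(-c4cc(=O)c5c(O)cc(O)cc5o4)ccc3O)c(-c3ccc(O)cc3)oc2c1 | target

## Step count and least certain steps

Total step count: 15. Longest linear sequence: 14 steps (steps 1 to 10 and 12 to 15, from 1 to 22); step 11 is a one-step side branch.

**Step 7 (key step, proposed new method).**
- Risk: methoxide may open the pyrone, after which the open polycarbonyl chain can fold by aldol condensations to benzenoid isomers. Retro-Claisen cleavage of the side chain may lead back towards 9. The cyclisation may also stall because the chelated ester is too weak an electrophile for the pyrone dienolate.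
- Fallback (known chemistry, ring C closed last instead of ring A): it sets out from deoxybenzoin 4 and returns at acid 16. The lithium enolate of 4 (LiN(SiMe3)2, THF, −78 °C) is C-acylated with commercial 2,6-difluoro-4-methoxybenzoyl chloride to give methyl 4-(benzyloxy)-3-[1-(4-(benzyloxy)phenyl)-3-(2,6-difluoro-4-methoxyphenyl)-1,3-dioxopropan-2-yl]benzoate F1 (keto or enol form). With K2CO3 in DMF at 80 °C the enolate oxygen displaces one fluoride ortho to the ketone and closes ring C to methyl 4-(benzyloxy)-3-{2-[4-(benzyloxy)phenyl]-5-fluoro-7-methoxy-4-oxo-4H-chromen-3-yl}benzoate F2. Sodium benzyl oxide in benzyl alcohol/THF replaces the remaining carbonyl-activated fluoride and exchanges the ester, giving benzyl 4-(benzyloxy)-3-{5-(benzyloxy)-2-[4-(benzyloxy)phenyl]-7-methoxy-4-oxo-4H-chromen-3-yl}benzoate F3, and LiOH hydrolysis gives 16. The methyl ether is then fixed by the choice of acyl chloride.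

**Step 4.**
- Risk: C-acylation at the hindered enamine carbon (flanked by the ortho-benzyloxy ring E) may be slow, so that dimerisation of the ketene or hydrolysis of the enamine back to 4 takes over.
- Fallback: it sets out from 4 and returns at 9. Soft enolisation of 4 (MgBr2·OEt2, iPr2NEt, CH2Cl2) and C-acylation with (E)-3-methoxybut-2-enoyl chloride F4 (from the corresponding acid and oxalyl chloride) gives methyl 4-(benzyloxy)-3-[1-(4-(benzyloxy)phenyl)-5-methoxy-1,3-dioxohex-4-en-2-yl]benzoate F5. Trifluoroacetic acid in CH2Cl2 closes F5 to pyrone 9 by conjugate addition of the enol oxygen and loss of methanol.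

**Step 5.**
- Risk: the lateral carbanion may add to the ring E ester of a second molecule. Proton transfer from the carboxylated product may stop the reaction early. The pyranylacetic acid may lose carbon dioxide on work-up.
- Fallback: the acetic acid arm is brought in with the ketene instead of by metalation; it sets out from 5 and 6 and returns at 10. Dioxinone 6 is deprotonated at its methyl group (LiN(SiMe3)2, THF, −78 °C) and trapped with allyl chloroformate to give prop-2-en-1-yl (2,2-dimethyl-4-oxo-4H-1,3-dioxin-6-yl)acetate F6. Heating F6 with enamine 5 in toluene, as in step 4, gives prop-2-en-1-yl {6-[4-(benzyloxy)phenyl]-5-[2-(benzyloxy)-5-(methoxycarbonyl)phenyl]-4-oxo-4H-pyran-2-yl}acetate F7. The zerovalent palladium complex Pd(PPh3)4 with morpholine in THF at rt removes the allyl group under neutral conditions and gives 10, which is taken on at once.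

**Step 13.**
- Risk: the acyl shift has to occur next to the 6-benzyloxy group of a bulky ester, so cleavage of the aryl ester back to 16 and 18 by adventitious hydroxide, or incomplete migration, may dominate.
- Fallback: direct C-acylation instead of O-acylation and shift; it sets out from 16 and 18 and returns at 20. Acid 16 is converted with oxalyl chloride and catalytic DMF into 4-(benzyloxy)-3-{5-(benzyloxy)-2-[4-(benzyloxy)phenyl]-7-methoxy-4-oxo-4H-chromen-3-yl}benzoyl chloride F8. F8 is added at −78 °C to the phenoxide–enolate made from 18 with LiN(SiMe3)2 (3.5 equiv) in THF, and the enolate carbon is acylated to give 20 after acidification.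

**Step 15.**
- Risk: the C2''=C3'' bond of ring F, which has no C3'' substituent, may be over-reduced, or the product may precipitate on the catalyst before all five benzyl groups are gone.
- Fallback: Lewis-acid debenzylation instead of hydrogenolysis, from 21 directly to 22 with BCl3 and pentamethylbenzene in CH2Cl2 at −78 °C. The cation scavenger takes up the benzyl groups, and the C7 methyl ether, which is not peri to a carbonyl, should survive at this temperature. No new compound is made (F0).

## Further compounds

F1 | step 7 | methyl 4-(benzyloxy)-3-[1-(4-(benzyloxy)phenyl)-3-(2,6-difluoro-4-methoxyphenyl)-1,3-dioxopropan-2-yl]benzoate | COC(=O)c1ccc(OCc2ccccc2)c(C(C(=O)c2ccc(OCc3ccccc3)cc2)C(=O)c2c(F)cc(OC)cc2F)c1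
F2 | step 7 | methyl 4-(benzyloxy)-3-{2-[4-(benzyloxy)phenyl]-5-fluoro-7-methoxy-4-oxo-4H-chromen-3-yl}benzoate | COC(=O)c1ccc(OCc2ccccc2)c(-c2c(-c3ccc(OCc4ccccc4)cc3)oc3cc(OC)cc(F)c3c2=O)c1
F3 | step 7 | benzyl 4-(benzyloxy)-3-{5-(benzyloxy)-2-[4-(benzyloxy)phenyl]-7-methoxy-4-oxo-4H-chromen-3-yl}benzoate | O=C(OCc1ccccc1)c1ccc(OCc2ccccc2)c(-c2c(-c3ccc(OCc4ccccc4)cc3)oc3cc(OC)cc(OCc4ccccc4)c3c2=O)c1
F4 | step 4 | (E)-3-methoxybut-2-enoyl chloride | CO/C(C)=C/C(=O)Cl
F5 | step 4 | methyl 4-(benzyloxy)-3-[1-(4-(benzyloxy)phenyl)-5-methoxy-1,3-dioxohex-4-en-2-yl]benzoate (E) | COC(=O)c1ccc(OCc2ccccc2)c(C(C(=O)c2ccc(OCc3ccccc3)cc2)C(=O)/C=C(C)/OC)c1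
F6 | step 5 | prop-2-en-1-yl (2,2-dimethyl-4-oxo-4H-1,3-dioxin-6-yl)acetate | C=CCOC(=O)CC1=CC(=O)OC(C)(C)O1
F7 | step 5 | prop-2-en-1-yl {6-[4-(benzyloxy)phenyl]-5-[2-(benzyloxy)-5-(methoxycarbonyl)phenyl]-4-oxo-4H-pyran-2-yl}acetate | C=CCOC(=O)Cc1cc(=O)c(-c2cc(C(=O)OC)ccc2OCc2ccccc2)c(-c2ccc(OCc3ccccc3)cc2)o1
F8 | step 13 | 4-(benzyloxy)-3-{5-(benzyloxy)-2-[4-(benzyloxy)phenyl]-7-methoxy-4-oxo-4H-chromen-3-yl}benzoyl chloride | O=C(Cl)c1ccc(OCc2ccccc2)c(-c2c(-c3ccc(OCc4ccccc4)cc3)oc3cc(OC)cc(OCc4ccccc4)c3c2=O)c1
F0 | step 15 | none | none
A1 | alternative 1 | methyl 3-{5-(benzyloxy)-2-[4-(benzyloxy)phenyl]-7-methoxy-4-oxo-4H-chromen-3-yl}-4-[(tert-butyldimethylsilyl)oxy]benzoate | COC(=O)c1ccc(O[Si](C)(C)C(C)(C)C)c(-c2c(-c3ccc(OCc4ccccc4)cc3)oc3cc(OC)cc(OCc4ccccc4)c3c2=O)c1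
A2 | alternative 1 | methyl coumalate (methyl 2-oxo-2H-pyran-5-carboxylate) | COC(=O)C1=COC(=O)C=C1
A3 | alternative 1 | 5-(benzyloxy)-2-[4-(benzyloxy)phenyl]-3-{2,2-bis[(tert-butyldimethylsilyl)oxy]ethenyl}-7-methoxy-4H-chromen-4-one | CC(C)(C)[Si](C)(C)OC(O[Si](C)(C)C(C)(C)C)=Cc1c(-c2ccc(OCc3ccccc3)cc2)oc2cc(OC)cc(OCc3ccccc3)c2c1=O
A4 | alternative 2 | 3-{2-(benzyloxy)-5-[5,7-bis(benzyloxy)-4-oxo-4H-chromen-2-yl]phenyl}-2-[4-(benzyloxy)phenyl]-5,7-dimethoxy-4H-chromen-4-one | COc1cc(OC)c2c(=O)c(-c3cc(-c4cc(=O)c5c(OCc6ccccc6)cc(OCc6ccccc6)cc5o4)ccc3OCc3ccccc3)c(-c3ccc(OCc4ccccc4)cc3)oc2c1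
A5 | alternative 2 | 5,7-bis(benzyloxy)-2-(4-(benzyloxy)-3-{2-[4-(benzyloxy)phenyl]-2-oxoethyl}phenyl)-4H-chromen-4-one | O=C(Cc1cc(-c2cc(=O)c3c(OCc4ccccc4)cc(OCc4ccccc4)cc3o2)ccc1OCc1ccccc1)c1ccc(OCc2ccccc2)cc1
A6 | alternative 2 | 2-fluoro-4,6-dimethoxybenzoyl chloride | COc1cc(F)c(C(=O)Cl)c(OC)c1
A7 | alternative 3 | 5-(benzyloxy)-3-[2-(benzyloxy)-5-(5,7-dihydroxy-4-oxo-4H-chromen-2-yl)phenyl]-2-[4-(benzyloxy)phenyl]-7-methoxy-4H-chromen-4-one | COc1cc(OCc2ccccc2)c2c(=O)c(-c3cc(-c4cc(=O)c5c(O)cc(O)cc5o4)ccc3OCc3ccccc3)c(-c3ccc(OCc4ccccc4)cc3)oc2c1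
A8 | alternative 3 | 2-iodobenzene-1,3,5-triyl triacetate | CC(=O)Oc1cc(OC(C)=O)c(I)c(OC(C)=O)c1
A9 | alternative 3 | 5-(benzyloxy)-3-[2-(benzyloxy)-5-ethynylphenyl]-2-[4-(benzyloxy)phenyl]-7-methoxy-4H-chromen-4-one | C#Cc1ccc(OCc2ccccc2)c(-c2c(-c3ccc(OCc4ccccc4)cc3)oc3cc(OC)cc(OCc4ccccc4)c3c2=O)c1
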